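**Plateau ratio.** The plateau ratio, [target] over [dissolved substrate] in the last two cedar readings, is 1.44. You are asked about the cedar flask itself, followed so far to 4.00 h, with the solid substrate stirred into a held gas.

| flask | solid substrate | gas | remark | time |
|---|---|---|---|---|
| cedar | 0.80 M | 30 mM (held) | the very flask that is asked about, followed so far |  |
| flask | 0.80 M | 30 mM (held) |  | 8.0 h |

cedar run (percent of the solid substrate charged)

| time / h | target / % | dissolved substrate / % | solid substrate / % |
|---|---|---|---|
| 0.200 | 1.8 | 14.2 | 83.9 |
| 0.667 | 9.8 | 27.6 | 56.2 |
| 1.00 | 15.2 | 28.6 | 38.3 |
| 1.50 | 22.4 | 33.2 | 17.5 |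
| 2.50 | 36.9 | 29.4 | 0 |
| 3.00 | 41.4 | 28.2 | 0.5 |
| 4.00 | 40.7 | 28.7 | 0.3 |

(readings scatter by 1 percentage point)

- solid substrate is a solid; its amount is given per volume of the solution
- at the start none of the gas is in solution
- at the start none of the solid substrate is in solution
- dissolved substrate means what is dissolved; the solid is not counted in it

- the target standing at 8.0 h, as a percentage of the solid substrate charged
- concentration of dissolved substrate in solution at 50 min, in percent of saturation
- the change that raises the amount of target at 8.0 h, in percent of the solid substrate charged most ("none" if none brings more than 2 percentage points) (Thursday's / Monday's / Sunday's / Friday's / none)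
- amount of target at 8.0 h, in percent of the solid substrate charged, after Friday's

- Thursday's: doubling the dissolution coefficient of the solid substrate, all else as stated
- Monday's: doubling the saturation concentration of gas, all else as stated
- Sunday's: doubling the solubility of the solid substrate, all else as stated
- Friday's: doubling the transfer coefficient of the gas, all else as stated

**Why these two.** In cedar, the solid substrate reads 0.5 % at 3.00 h. From there to 4.00 h, target shifts 0.7 percentage points and dissolved substrate 0.5 points, each less than the scatter of 1 point. The unseen part reads 30 points, then 30 points.

**My reckoning.** I carry the plateau forward and expect 41.0 % of target at 8.0 h. If the plateau ratio is an equilibrium ratio (thermodynamic control) at the gas level, Friday's, which keeps that level, leaves target near this figure. The ratio gives me no ranking of the other changes.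

**The forecast.** It gives 41 %, 50 %, Monday's and 42 %, on this ground: “Raising gas concentration should shift either case, so Monday's is best.”

**Flask result.** The flask gives 40.6 %, 59.8 %, Sunday's and 40.6 %.

    solid substrate + target → side product (k = 0.0450 M⁻¹ min⁻¹)
    gas ⇌ coupling partner, rate k2*(csat - [coupling partner]) (kL = 8.30 min⁻¹)
    solid substrate ⇌ dissolved substrate, rate k3*(cs3 - [dissolved substrate]) while solid is left; crystals form when [dissolved substrate] > cs3 (solubility = 0.380 M, k = 0.0330 min⁻¹)
    dissolved substrate + coupling partner ⇌ target (K = 50.0 M⁻¹, k = 0.780 M⁻¹ min⁻¹)

**Second flask.** Sunday's adds 13 points, more than the 9.8 points of Monday's. The neighbour flask charged with 2.0 M of solid substrate holds 11.5 % of dissolved substrate at 8.00 h. The plateau ratio turns that into 16.6 % of target, and that flask holds 17.3 %.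

(All runs were computed from invented constants; scatter was added.)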